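The readings stem from a simulated flask for substances that don't exist, noise included.

Slowness was what I noticed first in the alder flask: from 15.0 h to 40.0 h target rose by 2.8 percentage points, while starting material stood at 71.1%.

| setting | alder | elm | flask |
|---|---|---|---|
| starting material | 0.11 M | 0.11 M | 0.11 M |
| second substrate | 0.055 M | 0.055 M | 0.0550 M |
| coupling partner | 0.121 M | 0.121 M | 0.121 M |
| free catalyst | 22 mM | 22 mM | 22 mM |
| impurity | 11 mM | 11 mM | 11 mM |
| temperature | 100 °C | 106 °C | 100 °C |
| remark | the very flask that is asked about, followed so far | run made earlier |  |
| time |  |  | 40 h |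

- alder (time / h: target / %, starting material / %): 3.00: 14.4, 83.8; 8.00: 23.2, 76.1; 15.0: 26.9, 72.5; 40.0: 29.7, 71.1
- elm (time / h: target / %, starting material / %): 3.00: 16.5, 82.6; 8.00: 23.4, 77.7; 15.0: 25.1, 76.4; 40.0: 24.8, 75.8

(scatter of a reading: 0.5 percentage points)

- summer: at 40 h add coupling partner, 100% of the amount charged, then wait 20 h
- dusk: at 40 h take out 90% of the target then present, then wait 20 h
- winter: at 40 h add free catalyst, 50.0% of the amount charged, then wait 20 h
- noon: change nothing and wait 20 h more
- autumn: at 40 h raise the temperature by 20 K, then wait 20 h

- what is taken out of target is counted as made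
- additions bring no volume worth counting

* target, in percent of the starting material first charged, at 40 h
* the remedy with the largest gain of target, or "none" below 2 percentage points (summer / dusk / winter / noon / autumn / none)
* target present, with what was taken out counted in, in percent of the starting material first charged, after winter
* target present, with what was taken out counted in, in percent of the starting material first charged, after autumn

Step 1: For the present state I took the alder reading, 29.7%, with its scatter of 0.5 points.

Step 2: I followed one molecule of starting material. I wrote its chance of not becoming target as exp(−dose). The catalyst dose, the logarithm of one over the share not turned into target, was 0.352 in the alder flask. I took the dose to grow in step with the catalyst that worked.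

Step 3: The crude bracket for winter ran from that reading up to 100% of the charge.

Step 4: For my lower end, I let added catalyst work like the charged average. The dose then grew by 50.0%, which gave 41.1%.

Step 5: For my upper end, I supposed that c(impurity) = 11 mM had removed its equal of c(free catalyst) = 22 mM, and that the addition met no impurity. The dose then became twice its value, which gave 50.6%.

Step 6: My lower gain, 11 points, exceeded the margin, so I chose winter.

The forecast gave 29.7%, winter, 29.9% after autumn, and 35.5% after winter, with a range of 33% to 38%: “Fresh catalyst adds about half the original integrated conversion capacity”. That range lay below my bracket.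

The alder flask gave 29.4%, winter as best, 29.4% after autumn, and 41.5% after winter, inside my bracket and 6 points above the forecast. Winter multiplied the dose by 1.54. Without it, the alder flask had come to rest: after 400 h target stands at 29.4%, and the time allowed makes no difference. At 40.0 h, free catalyst is 0.0864% of its charge, with spent catalyst A at 49.9% and spent catalyst B at 50.0%, while 71% of starting material and 28% of coupling partner remain.

    starting material + free catalyst ⇌ catalyst intermediate A (K = 6.33 L mol⁻¹, k = 0.0252 L mol⁻¹ s⁻¹, Ea = 68.0 kJ mol⁻¹, ΔH = −5.00 kJ mol⁻¹)
    coupling partner + catalyst intermediate A → free catalyst + target (k = 0.00712 L mol⁻¹ s⁻¹, Ea = 79.0 kJ mol⁻¹)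
    second substrate + free catalyst ⇌ catalyst intermediate B (K = 405 L mol⁻¹, k = 0.199 L mol⁻¹ s⁻¹, Ea = 57.0 kJ mol⁻¹, ΔH = −52.0 kJ mol⁻¹)
    coupling partner + catalyst intermediate B → free catalyst + second product (k = 0.264 L mol⁻¹ s⁻¹, Ea = 52.0 kJ mol⁻¹)
    free catalyst → spent catalyst A (k = 6.17 × 10⁻⁵ s⁻¹, Ea = 129 kJ mol⁻¹)
    free catalyst + impurity → spent catalyst B (k = 1.76 L mol⁻¹ s⁻¹, Ea = 72.0 kJ mol⁻¹)
    (constants at 100 °C)

For the neighbour flask with 0.21 M of coupling partner, which like the alder flask made 0.0550 M of second product, I scaled the dose by the ratio of partner charged beyond that amount, which gave 56.3%. The computed result was 54.2%.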